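The runs come from a simulation for an exercise, noise included.

Read at 5.0 d, the amount of target in the flask depends on what stops it, and two views part on exactly that.

in all of them: starting material 15 mM; free catalyst 15 µM; added ligand 24 µM

| run | second substrate | remark | time |
|---|---|---|---|
| autumn | 10 mM | run made earlier |  |
| dusk | 22 mM | run made earlier |  |
| flask | 15.0 mM |  | 5.0 d |

| run | time / d | target / % | starting material / % |
|---|---|---|---|
| autumn | 0.500 | 11.5 | 88.7 |
| autumn | 0.833 | 17.2 | 81.9 |
| autumn | 1.04 | 20.8 | 78.8 |
| autumn | 1.67 | 27.9 | 71.5 |
| autumn | 2.50 | 37.5 | 62.9 |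
| autumn | 4.00 | 48.9 | 51.9 |
| autumn | 6.00 | 57.0 | 44.7 |
| dusk | 0.833 | 12.1 | 88.3 |
| dusk | 1.67 | 21.4 | 78.4 |
| dusk | 2.50 | 30.8 | 69.5 |
| dusk | 3.00 | 34.5 | 65.3 |
| dusk | 4.00 | 42.8 | 57.3 |
| dusk | 5.00 | 49.0 | 51.2 |
| dusk | 6.00 | 53.8 | 46.7 |

(readings scatter by 0.5 percentage points)

- the analysis behind the earlier runs scatters by 0.5 percentage points, standard deviation

1. concentration of target at 5.0 d, in mM
2. concentration of starting material at 5.0 d, in mM

The forecast holds that second substrate “is also a true reactant”. On that view second substrate is used one for one with starting material, and its charge of 15.0 mM runs down together with the 15 mM of starting material. The forecast gives 8.1 mM target and 6.95 mM starting material.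

I hold that second substrate merely competes for the catalyst, while target climbs towards an equilibrium with starting material. Late in the autumn run the mean rate falls from 1.14 mM d⁻¹ to 0.608 mM d⁻¹ as target rises. Taken as proportional to the distance from a fixed amount, that gives a constant of 0.364 d⁻¹. The line reaches zero rate at 9.61 mM, which I call the ceiling, the target reachable under thermodynamic control. It is a reading and carries the scatter.

The start gives the other end. Mean rates to the first readings are 3.45 mM d⁻¹ in the autumn run and 2.18 mM d⁻¹ in the dusk run. Interpolating their reciprocals to this flask's charge gives 2.78 mM d⁻¹, so a constant of 0.289 d⁻¹ against the ceiling. Second substrate runs down during the flask, so I join the ends with the mean constant, 0.326 d⁻¹. My reckoning gives 7.73 mM target, less than the forecast, and 7.27 mM starting material.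

The flask gives 7.73 mM target and 7.27 mM starting material, so the forecast stands within its margin.

    starting material + free catalyst ⇌ catalyst intermediate A (K = 42.0 M⁻¹, k = 12900 M⁻¹ h⁻¹)
    catalyst intermediate A ⇌ free catalyst + target (K = 0.0410 M, k = 85.7 h⁻¹)
    second substrate + free catalyst ⇌ catalyst intermediate B (K = 337 M⁻¹, k = 14900 M⁻¹ h⁻¹)
    catalyst intermediate B → free catalyst + second product (k = 39.2 h⁻¹)
    free catalyst + added ligand ⇌ idle complex (K = 1.90 × 10⁵ M⁻¹, k = 7920 M⁻¹ h⁻¹)

The flask's target is 80.4 % of the ceiling, and the amount of second product there is 13.9 mM, more than the target; in the scheme second substrate competes for free catalyst. The reactant view has its region in the autumn run, whose 10 mM charge lies near the ceiling, so there a stop at that charge and a stop at the ceiling look alike. The forecast's number belongs to this ligand charge. With 0.0096 mM added ligand I keep the ceiling, and that neighbouring flask then needs a constant of 0.565 d⁻¹ against the joined 0.326 d⁻¹. At 5.00 d it gives 9.04 mM target and 5.96 mM starting material.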